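**Retrosynthetic overview**
1. The target is a dehydro-dimer (2 × C17H18O5 − 2 H − H2O) of one monomer, (2S,4R)-5-hydroxy-7,8-dimethoxyflavan-4-ol. This follows the presumed biogenesis: phenol oxidation, C6–C8'' coupling, ketalisation, loss of the C4'' hydroxyl.
2. The last ring (dihydrofuran/ketal) is cut at C8a''–O5 (retro syn-SN2′, water back on C4'') and at C6–C8''. Both bonds and both quaternary centres form in one flask: half of the monomer is oxidised to its p-quinone monoketal, and the other half attacks it as a magnesium phenolate.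
3. The pseudo-axial C4 hydroxyl relays the stereochemistry (C2 → C4 → C8''/C8a''). It comes from the 2,4-cis alcohol by o-quinone methide/benzylic cation hydration.
4. C2 and the cis alcohol come from a reductive kinetic resolution of the racemic 5-hydroxyflavanone. Its pyranone ring comes from chalcone → flavanone oxa-Michael closure.
5. Ring order: pyran ring (made once, serves both halves) → dearomatisation of ring A of one half → dihydrofuran ring.

Assumption: flavonoid numbering is used (plain locants for the flavan-4-ol half, doubly primed locants for the dearomatised half), and the acetophenone starting material is taken as a catalogue compound.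

**Step 1**
Reactants: 1 2'-hydroxy-3',4',6'-trimethoxyacetophenone; 2 benzaldehyde
Product: 4 (±)-5,7,8-trimethoxyflavanone, via chalcone 3 (not isolated)
Conditions: KOH (3 equiv), EtOH, rt; then AcOH to pH 6, reflux
Reagents that add atoms: none
Why: Claisen–Schmidt condensation gives 3, and the KOAc formed on neutralisation catalyses the chalcone–flavanone isomerisation (6-endo-trig oxa-Michael, the closure performed by chalcone isomerase); only the 2'-OH is free, so only the 7,8-dimethoxy pattern can form, the 6'-OMe twists the enone and pushes the equilibrium to 4, and C2 is still racemic.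

**Step 2**
Reactants: 4 (±)-5,7,8-trimethoxyflavanone
Product: 5 (±)-5-hydroxy-7,8-dimethoxyflavanone
Conditions: BCl3 (1.2 equiv), CH2Cl2, −78 → 0 °C; H2O work-up
Reagents that add atoms: none
Why: Chelation-directed aryl methyl ether cleavage, in which BCl3 bound to the C4 carbonyl removes only the peri 5-O-methyl group while the 7- and 8-OMe groups and the pyranone ring survive at low temperature; no stereocentre is set.

**Step 3**
Reactants: 5 (±)-5-hydroxy-7,8-dimethoxyflavanone
Product: 7 (2S,4R)-5-hydroxy-7,8-dimethoxyflavan-4-ol, via (2S,4S)-flavan-4-ol 6 (not isolated)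
Conditions: [Cp*RhCl((S,S)-TsDPEN)] (1 mol %), HCO2Na (5 equiv), H2O/EtOAc, 30 °C, to 50 % conversion; phase cut; then THF/aq NaOAc–AcOH buffer (pH 4.5), 5 mM, 25 °C; Et3N-washed silica
Reagents that add atoms: water, O
Why: Noyori–Ikariya asymmetric transfer hydrogenation run as a kinetic resolution, where the (S,S)-catalyst creates 4S, which is the favoured cis outcome only for the (2S)-ketone, so 6 forms in high ee and the (2R)-ketone stays behind (this fixes C2); acid-catalysed epimerisation of the flavan-4-ol through its benzylic cation/o-quinone methide then lets water add along the axial trajectory of the half-chair (2-Ph equatorial), giving the pseudo-axial 4R alcohol, which also avoids the peri contact with O5, and high dilution in water suppresses C4→C6 self-condensation.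

**Step 4**
Reactants: 7 (2S,4R)-5-hydroxy-7,8-dimethoxyflavan-4-ol (two molecules)
Product: 11 6''-demethoxyneocalycopterone, via quinone monoketal 8 (not isolated), via bromomagnesium phenolate 9 (not isolated), via C6–C8'' dienone 10 (not isolated)
Conditions: PhI(OAc)2 (0.50 equiv), NaHCO3, MeOH, −20 °C; evaporate cold, filter; CH2Cl2/toluene, 4 Å MS, MgBr2·OEt2 (2.5 equiv), Et3N (1.2 equiv), −40 → 0 °C; then THF/aq NaOAc–AcOH buffer (pH 5), rt
Reagents that add atoms: methanol, CO
Why: Proposed new method: PhI(OAc)2/MeOH turns exactly half of 7 into 8 (routine oxidative dearomatisation of a 4-methoxyphenol), and in the non-coordinating medium phenolate 9 binds the β-face ketal oxygen of 8 through magnesium and delivers its only free ortho carbon C6 to the ketal carbon C8'' in a six-membered chelate, that is 1,2-substitution rather than attack at the soft C6'' position, as in the ortho-specific Casiraghi–Skattebøl reactions of magnesium phenolates with orthoesters, aldehydes and enals (closest known type, next to acid-promoted quinone monoketal couplings); the pseudo-axial C4''–OH of 8 hydrogen-bonds to the phenolate oxygen and selects the face anti to the C2'' phenyl (sets 8''S), then O5 of 10 closes on C8a'' on the same face while the π-aligned axial C4''–OH leaves (syn-SN2′, the oxa-Michael/dehydration end game of Pummerer's ketone and usnic acid), which can only give the cis-fused ring and the anomerically favoured axial aryl ketal (8a''S); the in-plane C4–H of the trans series resists over-oxidation to the flavanone, no Brønsted acid meets a free nucleophilic arene so C2, C2'' and C4 stay untouched, and traces of (2R)-monomer end up in separable diastereomers.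

**Compound list**
1 | 2'-hydroxy-3',4',6'-trimethoxyacetophenone | CC(=O)c1c(O)c(OC)c(OC)cc1OC | starting material
2 | benzaldehyde | O=Cc1ccccc1 | starting material
3 | (E)-2'-hydroxy-3',4',6'-trimethoxychalcone | COc1cc(OC)c(C(=O)/C=C/c2ccccc2)c(O)c1OC | intermediate
4 | (±)-5,7,8-trimethoxyflavanone (racemic at C2) | COc1cc(OC)c2C(=O)CC(c3ccccc3)Oc2c1OC | intermediate
5 | (±)-5-hydroxy-7,8-dimethoxyflavanone (racemic at C2) | COc1cc(O)c2C(=O)CC(c3ccccc3)Oc2c1OC | intermediate
6 | (2S,4S)-5-hydroxy-7,8-dimethoxyflavan-4-ol (2,4-cis, 4-OH pseudo-equatorial) | COc1cc(O)c2c(c1OC)O[C@H](c1ccccc1)C[C@@H]2O | intermediate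
7 | (2S,4R)-5-hydroxy-7,8-dimethoxyflavan-4-ol (2,4-trans, 4-OH pseudo-axial) | COc1cc(O)c2c(c1OC)O[C@H](c1ccccc1)C[C@H]2O | intermediate
8 | (2S,4R)-4-hydroxy-7,8,8-trimethoxy-2-phenyl-2,3,4,8-tetrahydro-5H-chromen-5-one (p-quinone monoketal of 7) | COC1=CC(=O)C2=C(O[C@H](c3ccccc3)C[C@H]2O)C1(OC)OC | intermediate
9 | bromomagnesium 5-phenolate of 7 | COc1cc([O-])c2c(c1OC)O[C@H](c1ccccc1)C[C@H]2O.[Mg+2].[Br-] | intermediate
10 | (2S,4R)-6-[(2S,4R,8S)-4-hydroxy-7,8-dimethoxy-5-oxo-2-phenyl-3,4,5,8-tetrahydro-2H-chromen-8-yl]-5-hydroxy-7,8-dimethoxyflavan-4-ol (aryl on the face anti to the 2''-phenyl) | COC1=CC(=O)C2=C(O[C@H](c3ccccc3)C[C@H]2O)[C@]1(OC)c1c(O)c2c(c(OC)c1OC)O[C@H](c1ccccc1)C[C@H]2O | intermediate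
11 | 6''-demethoxyneocalycopterone, (2S,4R,2''S,8''S,8a''S): 4-OH trans to 2-Ph; O-aryl at C8a'' and aryl at C8'' cis to each other and trans to 2''-Ph; 8''-OMe on the opposite face | COC1=CC(=O)C2=CC[C@@H](c3ccccc3)O[C@]23Oc2c4c(c(OC)c(OC)c2[C@]13OC)O[C@H](c1ccccc1)C[C@H]4O | target

**Total step count:** 4. **Longest linear sequence:** 4.

**Steps most likely to fail**

**Step 4.** Three things can go wrong. C6 of 9 may attack the soft C6'' position of 8 and give a biaryl. MgBr2 may ionise the axial benzylic hydroxyl of 9 and give C4→C6 oligomers. O5 may close on C7'' instead of C8a''.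

The fallback is a hetero-coupling with a blocked C6''. It sets out from 7 and comes back at 11. NBS (1.0 equiv) in CH2Cl2 at −78 °C brominates the only free aromatic position and gives (2S,4R)-6-bromo-5-hydroxy-7,8-dimethoxyflavan-4-ol F1. PhI(OAc)2 (1.0 equiv), NaHCO3 and MeOH give the isolated 6-bromo quinone monoketal F2. Union of F2 with 9, made from a second portion of 7, can now occur only at the ketal carbon and gives the bromo dienone F3. F3 closes in the buffer to 6''-bromo-6''-demethoxyneocalycopterone F4. Pd(PPh3)4 and Bu3SnH in THF then remove the vinylic bromine.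

**Step 3.** The chelated, peri-hindered ketone may be reduced slowly or with a low selectivity factor. The buffer equilibrium may also leave too much cis alcohol.

The fallback replaces the metal-catalysed reductive resolution by an acylative enzymatic one, and the equilibration by an inversion. It sets out from 5 and comes back at 7. NaBH4 in MeOH/THF at 0 °C gives the racemic 2,4-cis alcohol F5. Candida antarctica lipase B with vinyl acetate in MTBE acetylates only the (2R,4R)-enantiomer (Kazlauskas rule) to the (2R,4R)-4-acetate F6 and leaves 6, which is isolated here. A Mitsunobu reaction (4-nitrobenzoic acid, DIAD, PPh3, THF, −20 °C) gives the 2,4-trans 4-nitrobenzoate F7. K2CO3 in aqueous THF releases 7.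

**Step 2.** The Lewis acid may open the pyranone. With both ortho hydroxyls then free, it can re-close to the 5-hydroxy-6,7-dimethoxy isomer. The crowded 8-OMe may also be cleaved.

The fallback moves the unmasking of O5 to a neutral hydrogenolysis. It sets out from 1 and comes back at 5. BCl3 on the robust ketone 1 gives 2',6'-dihydroxy-3',4'-dimethoxyacetophenone F8. BnBr (1.0 equiv) and K2CO3 in acetone alkylate the less hindered hydroxyl to give 6'-benzyloxy-2'-hydroxy-3',4'-dimethoxyacetophenone F9. Condensation with 2 under the step 1 conditions gives the benzyloxy chalcone F10 and then (±)-5-benzyloxy-7,8-dimethoxyflavanone F11. H2 over Pd/C in EtOAc gives 5.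

**Further compounds**
F1 | step 4 | (2S,4R)-6-bromo-5-hydroxy-7,8-dimethoxyflavan-4-ol | COc1c(Br)c(O)c2c(c1OC)O[C@H](c1ccccc1)C[C@H]2O
F2 | step 4 | (2S,4R)-6-bromo-4-hydroxy-7,8,8-trimethoxy-2-phenyl-2,3,4,8-tetrahydro-5H-chromen-5-one | COC1=C(Br)C(=O)C2=C(O[C@H](c3ccccc3)C[C@H]2O)C1(OC)OC
F3 | step 4 | 6''-bromo analogue of dienone 10 | COC1=C(Br)C(=O)C2=C(O[C@H](c3ccccc3)C[C@H]2O)[C@]1(OC)c1c(O)c2c(c(OC)c1OC)O[C@H](c1ccccc1)C[C@H]2O
F4 | step 4 | 6''-bromo-6''-demethoxyneocalycopterone | COC1=C(Br)C(=O)C2=CC[C@@H](c3ccccc3)O[C@]23Oc2c4c(c(OC)c(OC)c2[C@]13OC)O[C@H](c1ccccc1)C[C@H]4O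
F5 | step 3 | racemic 2,4-cis-5-hydroxy-7,8-dimethoxyflavan-4-ol (both enantiomers) | COc1cc(O)c2c(c1OC)O[C@H](c1ccccc1)C[C@@H]2O.COc1cc(O)c2c(c1OC)O[C@@H](c1ccccc1)C[C@H]2O
F6 | step 3 | (2R,4R)-4-acetoxy-5-hydroxy-7,8-dimethoxyflavan | COc1cc(O)c2c(c1OC)O[C@@H](c1ccccc1)C[C@H]2OC(C)=O
F7 | step 3 | (2S,4R)-5-hydroxy-7,8-dimethoxyflavan-4-yl 4-nitrobenzoate | COc1cc(O)c2c(c1OC)O[C@H](c1ccccc1)C[C@H]2OC(=O)c1ccc(cc1)[N+](=O)[O-]
F8 | step 2 | 2',6'-dihydroxy-3',4'-dimethoxyacetophenone | CC(=O)c1c(O)c(OC)c(OC)cc1O
F9 | step 2 | 6'-benzyloxy-2'-hydroxy-3',4'-dimethoxyacetophenone | CC(=O)c1c(O)c(OC)c(OC)cc1OCc1ccccc1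
F10 | step 2 | (E)-6'-benzyloxy-2'-hydroxy-3',4'-dimethoxychalcone | COc1cc(OCc2ccccc2)c(C(=O)/C=C/c2ccccc2)c(O)c1OC
F11 | step 2 | (±)-5-benzyloxy-7,8-dimethoxyflavanone | COc1cc(OCc2ccccc2)c2C(=O)CC(c3ccccc3)Oc2c1OC
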